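**Plan**

- Retrosynthesis: after removal of eleven benzyl ethers, the upper unit is cut at two bonds of one carbon, C4–C4a (ring C) and C4–C8 of the middle unit. C4 thus becomes the acetal carbon of an acyclic C3 chain that already carries ring B on C2 and ring A as the C2–O aryl ether. The same double cut is made in the middle unit, and C4–C4a plus C4–H in the lower unit.
- Enabling feature: C4 of each extender unit lies between two phloroglucinol-type rings. C4a of its own ring A (ortho/para to O1, O5, O7) can close ring C on an oxocarbenium ion at C4. The same three oxygens then stabilise the C4 cation, so C8 of the next unit can add; one aldehyde-level carbon is arylated twice.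
- Forward: one Z-alkene gives both enantiomers of the acyclic acetal. Lower ring C arises by reductive cyclisation of the hydroxy acetal (its 3-OH stays free, the usual state of the nucleophilic partner), middle ring C together with the first interflavan bond, and upper ring C last, together with the second interflavan bond; global hydrogenolysis follows.
- Stereochemistry: C2/C3 of every unit come from Jacobsen–Katsuki epoxidation of the Z-alkene (the catalyst enantiomer selects the series) and SN2 inversion by a phenoxide at the benzylic carbon, which gives 2,3-cis. C4 of both extender units comes from attack anti to the 3-benzyloxy group of the flavan-4-yl cation, which gives 3,4-trans.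

Key step: step 11

Remark: the target is read as epiafzelechin-(4β→8)-ent-epiafzelechin-(4α→8)-epiafzelechin, with upper unit (2R,3R,4R), middle unit (2S,3S,4R) and lower unit (2R,3R). The sense of induction of the salen catalysts is assumed to follow that known for cis-cinnamates and cis-β-methylstyrene; were it opposite, the catalysts of steps 3 and 6 would change places.

**Route**

Step 1
Reactants: 1 1-(benzyloxy)-4-iodobenzene; 2 3,3-diethoxyprop-1-yne
Product: 3 1-(benzyloxy)-4-(3,3-diethoxyprop-1-yn-1-yl)benzene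
Conditions: PdCl2(PPh3)2 (2 mol%), CuI (4 mol%), Et3N, THF, rt
Reagents that add atoms: none
Why: Sonogashira coupling of an aryl iodide with a terminal alkyne, to which the acetal and the benzyl ether are inert.

Step 2
Reactants: 3 1-(benzyloxy)-4-(3,3-diethoxyprop-1-yn-1-yl)benzene
Product: 4 1-(benzyloxy)-4-[(1Z)-3,3-diethoxyprop-1-en-1-yl]benzene
Conditions: H2 (1 atm), Pd/CaCO3 poisoned with Pb(OAc)2 (Lindlar catalyst), quinoline, EtOAc, rt, stopped after one equivalent of H2
Reagents that add atoms: none
Why: Lindlar semihydrogenation adds H2 syn to the alkyne and should give the Z-alkene, the aryl benzyl ether being stable to the poisoned catalyst.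

Step 3
Reactants: 4 1-(benzyloxy)-4-[(1Z)-3,3-diethoxyprop-1-en-1-yl]benzene
Product: 5 (2S,3S)-2-[4-(benzyloxy)phenyl]-3-(diethoxymethyl)oxirane (cis)
Conditions: (S,S)-[N,N'-bis(3,5-di-tert-butylsalicylidene)-1,2-cyclohexanediaminato]MnCl (Jacobsen catalyst, trivalent manganese, 5 mol%), 4-phenylpyridine N-oxide (0.2 equiv), aq. NaOCl buffered to pH 11.3 with Na2HPO4, CH2Cl2, 0 °C; filtration through basic Al2O3, used at once
Reagents that add atoms: sodium hypochlorite, [Na+].[O-]Cl
Why: Jacobsen–Katsuki epoxidation of a cis-disubstituted aryl alkene, in which side-on approach of the Z-olefin to the oxo-manganese salen species should set both centres (the future C2 and C3 of the upper and lower units) with the cis geometry kept, while the basic two-phase medium spares the acid-labile epoxide and acetal.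

Step 4
Reactants: 5 (2S,3S)-2-[4-(benzyloxy)phenyl]-3-(diethoxymethyl)oxirane; 6 3,5-bis(benzyloxy)phenol
Product: 7 (2S,3R)-3-[4-(benzyloxy)phenyl]-3-[3,5-bis(benzyloxy)phenoxy]-1,1-diethoxypropan-2-ol
Conditions: Cs2CO3 (0.3 equiv), 6 (1.3 equiv), DMF, 60 °C
Reagents that add atoms: none
Why: base-mediated SN2 ring opening of an aryl oxirane by a phenoxide at the benzylic carbon (the other carbon is hindered and inductively deactivated by the acetal), where inversion turns the cis-epoxide into the syn aryloxy alcohol that corresponds to a 2,3-cis flavan, and the cesium phenoxide in DMF should react at oxygen.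

Step 5
Reactants: 7 (2S,3R)-3-[4-(benzyloxy)phenyl]-3-[3,5-bis(benzyloxy)phenoxy]-1,1-diethoxypropan-2-ol
Product: 8 (2S,3R)-2-(benzyloxy)-3-[4-(benzyloxy)phenyl]-3-[3,5-bis(benzyloxy)phenoxy]propanal diethyl acetal
Conditions: NaH, BnBr, Bu4NI (cat.), THF–DMF, 0 °C to rt
Reagents that add atoms: benzyl bromide, BrCc1ccccc1
Why: Williamson etherification of the secondary alkoxide, which touches no stereocentre and leaves the acetal intact.

Step 6
Reactants: 4 1-(benzyloxy)-4-[(1Z)-3,3-diethoxyprop-1-en-1-yl]benzene
Product: 9 (2R,3R)-2-[4-(benzyloxy)phenyl]-3-(diethoxymethyl)oxirane (cis)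
Conditions: (R,R)-[N,N'-bis(3,5-di-tert-butylsalicylidene)-1,2-cyclohexanediaminato]MnCl (Jacobsen catalyst, trivalent manganese, 5 mol%), 4-phenylpyridine N-oxide (0.2 equiv), aq. NaOCl buffered to pH 11.3 with Na2HPO4, CH2Cl2, 0 °C; filtration through basic Al2O3, used at once
Reagents that add atoms: sodium hypochlorite, [Na+].[O-]Cl
Why: the same Jacobsen–Katsuki epoxidation with the enantiomeric catalyst should give the mirror-image cis-epoxide, which carries the future C2 and C3 of the middle (ent) unit.

Step 7
Reactants: 9 (2R,3R)-2-[4-(benzyloxy)phenyl]-3-(diethoxymethyl)oxirane; 6 3,5-bis(benzyloxy)phenol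
Product: 10 (2R,3S)-3-[4-(benzyloxy)phenyl]-3-[3,5-bis(benzyloxy)phenoxy]-1,1-diethoxypropan-2-ol
Conditions: Cs2CO3 (0.3 equiv), 6 (1.3 equiv), DMF, 60 °C
Reagents that add atoms: none
Why: the same benzylic SN2 epoxide opening by the phenoxide with inversion, giving the syn aryloxy alcohol of the ent series.

Step 8
Reactants: 10 (2R,3S)-3-[4-(benzyloxy)phenyl]-3-[3,5-bis(benzyloxy)phenoxy]-1,1-diethoxypropan-2-ol
Product: 11 (2R,3S)-2-(benzyloxy)-3-[4-(benzyloxy)phenyl]-3-[3,5-bis(benzyloxy)phenoxy]propanal diethyl acetal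
Conditions: NaH, BnBr, Bu4NI (cat.), THF–DMF, 0 °C to rt
Reagents that add atoms: benzyl bromide, BrCc1ccccc1
Why: Williamson etherification as in step 5, with no stereocentre involved.

Step 9
Reactants: 7 (2S,3R)-3-[4-(benzyloxy)phenyl]-3-[3,5-bis(benzyloxy)phenoxy]-1,1-diethoxypropan-2-ol
Product: 13 5,7,4'-tri-O-benzyl-(–)-epiafzelechin, via 4-ethoxyflavan-3-ol 12 (not isolated)
Conditions: Et3SiH (5 equiv), BF3·OEt2 (2 equiv), CH2Cl2 (0.01 M), –78 to –20 °C; sat. aq. NaHCO3
Reagents that add atoms: none
Why: reductive Friedel–Crafts cyclisation, in which BF3 ionises the acetal, the tethered 3,5-bis(benzyloxy)phenyl ether should close ring C on the oxocarbenium ion faster than the silane reduces it, and the 4-ethoxyflavan-3-ol 12 re-ionises to the flavan-4-yl cation that Et3SiH reduces (ionic hydrogenation), while the hydroxyl should stay free because silicon leaves as the fluorosilane and C2 and C3 are untouched.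

Step 10
Reactants: 11 (2R,3S)-2-(benzyloxy)-3-[4-(benzyloxy)phenyl]-3-[3,5-bis(benzyloxy)phenoxy]propanal diethyl acetal; 13 5,7,4'-tri-O-benzyl-(–)-epiafzelechin
Product: 15 hepta-O-benzyl ent-epiafzelechin-(4α→8)-epiafzelechin, via ent-4-ethoxyflavan 14 (not isolated)
Conditions: 13 (4 equiv, excess to be recovered), TMSOTf (0.3 equiv), 4 Å molecular sieves, CH2Cl2, slow addition of 11, –78 to –40 °C; Et3N quench
Reagents that add atoms: none
Why: Proposed new method: the acetal is ionised to an oxocarbenium ion, the tethered 3,5-bis(benzyloxy)phenyl ether closes ring C by a six-membered Friedel–Crafts attack to give 14, loss of ethoxide then gives the flavan-4-yl cation, and C8 of 13 (used with its 3-hydroxyl free, as is usual for the nucleophile) adds anti to the 3-benzyloxy group (3,4-trans, 4α in the ent series); the closest known reaction types are the acid-mediated cyclisation of aryloxy-aldehyde acetals and the Lewis-acid 4→8 coupling of 4-alkoxyflavans with flavan nucleophiles.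

Step 11
Reactants: 8 (2S,3R)-2-(benzyloxy)-3-[4-(benzyloxy)phenyl]-3-[3,5-bis(benzyloxy)phenoxy]propanal diethyl acetal; 15 hepta-O-benzyl ent-epiafzelechin-(4α→8)-epiafzelechin
Product: 17 undeca-O-benzyl epiafzelechin-(4β→8)-ent-epiafzelechin-(4α→8)-epiafzelechin, via 4-ethoxyflavan 16 (not isolated)
Conditions: 15 (2.5 equiv, excess to be recovered), TMSOTf (0.3 equiv), 4 Å molecular sieves, CH2Cl2, slow addition of 8, –78 to –40 °C; Et3N quench
Reagents that add atoms: none
Why: Proposed new method: TMSOTf ionises the diethyl acetal of 8 to an α-benzyloxy oxocarbenium ion at C4, the tethered 3,5-bis(benzyloxy)phenyl ether (the future ring A) attacks it through the carbon ortho to the ether oxygen (the future C4a) so that ring C closes as 4-ethoxyflavan 16, and loss of the ethoxy group then gives the 5,7-bis(benzyloxy)flavan-4-yl cation (stabilised by O1, O5 and O7), which is captured by C8 of the ent-epiafzelechin unit of 15. The closest known reactions are the acid-mediated Friedel–Crafts cyclisation of aryloxy-aldehyde acetals to benzofurans and chromenes and the TMSOTf-promoted 4→8 coupling of 4-alkoxyflavan-3-ol benzyl ethers with flavan nucleophiles; new is their fusion, so that ring C and the interflavan bond arise in one operation from an acyclic precursor. The one ring formed, ring C, closes by a six-membered 6-exo-trig Friedel–Crafts attack of an arene carbon on the exocyclic C=O+ bond, and the two ortho positions of the phenoxy ring are equivalent. C2 and C3 are carried unchanged from 8, and the one new stereocentre, C4, is set when the nucleophile adds to the half-chair cation (2-aryl equatorial) anti to the pseudo-axial 3-benzyloxy group, which gives the 3,4-trans (4β) bond. The step needs cyclisation ahead of intermolecular capture of the first cation (secured by the six-membered intramolecular reach of a phloroglucinol-type ring; the reverse order would still lead to the same skeleton, though C4 would then be set in the ring closure), attack by C8 and not C6 of 15 (C8 of its upper unit lies between O1 and one benzyloxy group, both C6 positions between two) and a single coupling (excess 15, slow addition of 8). The free 3-hydroxyl of the lower unit of 15 should be tolerated, because capture of either cation at oxygen is reversible under the Lewis acid while C-arylation is not.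

Step 12
Reactants: 17 undeca-O-benzyl epiafzelechin-(4β→8)-ent-epiafzelechin-(4α→8)-epiafzelechin
Product: 18 epiafzelechin-(4β→8)-ent-epiafzelechin-(4α→8)-epiafzelechin (CNP0191553.2)
Conditions: H2 (1 atm), Pd(OH)2/C, THF–MeOH–H2O, rt; filtration, lyophilisation
Reagents that add atoms: none
Why: catalytic hydrogenolysis of all eleven benzyl ethers, the standard last step for benzylated proanthocyanidins, which should leave the C4–aryl bonds, the C2–O1 bonds and every stereocentre untouched.

**Compound list**

1 | 1-(benzyloxy)-4-iodobenzene | Ic1ccc(OCc2ccccc2)cc1 | starting material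
2 | 3,3-diethoxyprop-1-yne | C#CC(OCC)OCC | starting material
3 | 1-(benzyloxy)-4-(3,3-diethoxyprop-1-yn-1-yl)benzene | CCOC(OCC)C#Cc1ccc(OCc2ccccc2)cc1 | intermediate
4 | 1-(benzyloxy)-4-[(1Z)-3,3-diethoxyprop-1-en-1-yl]benzene | CCOC(OCC)/C=C\c1ccc(OCc2ccccc2)cc1 | intermediate
5 | (2S,3S)-2-[4-(benzyloxy)phenyl]-3-(diethoxymethyl)oxirane (cis) | CCOC(OCC)[C@H]1O[C@H]1c1ccc(OCc2ccccc2)cc1 | intermediate
6 | 3,5-bis(benzyloxy)phenol | Oc1cc(OCc2ccccc2)cc(OCc2ccccc2)c1 | starting material
7 | (2S,3R)-3-[4-(benzyloxy)phenyl]-3-[3,5-bis(benzyloxy)phenoxy]-1,1-diethoxypropan-2-ol | CCOC(OCC)[C@@H](O)[C@H](Oc1cc(OCc2ccccc2)cc(OCc2ccccc2)c1)c1ccc(OCc2ccccc2)cc1 | intermediate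
8 | (2S,3R)-2-(benzyloxy)-3-[4-(benzyloxy)phenyl]-3-[3,5-bis(benzyloxy)phenoxy]propanal diethyl acetal | CCOC(OCC)[C@@H](OCc1ccccc1)[C@H](Oc1cc(OCc2ccccc2)cc(OCc2ccccc2)c1)c1ccc(OCc2ccccc2)cc1 | intermediate
9 | (2R,3R)-2-[4-(benzyloxy)phenyl]-3-(diethoxymethyl)oxirane (cis) | CCOC(OCC)[C@@H]1O[C@@H]1c1ccc(OCc2ccccc2)cc1 | intermediate
10 | (2R,3S)-3-[4-(benzyloxy)phenyl]-3-[3,5-bis(benzyloxy)phenoxy]-1,1-diethoxypropan-2-ol | CCOC(OCC)[C@H](O)[C@@H](Oc1cc(OCc2ccccc2)cc(OCc2ccccc2)c1)c1ccc(OCc2ccccc2)cc1 | intermediate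
11 | (2R,3S)-2-(benzyloxy)-3-[4-(benzyloxy)phenyl]-3-[3,5-bis(benzyloxy)phenoxy]propanal diethyl acetal | CCOC(OCC)[C@H](OCc1ccccc1)[C@@H](Oc1cc(OCc2ccccc2)cc(OCc2ccccc2)c1)c1ccc(OCc2ccccc2)cc1 | intermediate
12 | (2R,3R)-5,7-bis(benzyloxy)-2-[4-(benzyloxy)phenyl]-4-ethoxychroman-3-ol (4-ethoxy-5,7,4'-tri-O-benzylepiafzelechin, C4 epimers; not isolated) | O(Cc5ccccc5)c1ccc([C@H]2Oc3cc(OCc5ccccc5)cc(OCc5ccccc5)c3C(OCC)[C@H]2O)cc1 | intermediate
13 | 5,7,4'-tri-O-benzyl-(–)-epiafzelechin, (2R,3R)-5,7-bis(benzyloxy)-2-[4-(benzyloxy)phenyl]chroman-3-ol | O(Cc5ccccc5)c1ccc([C@H]2Oc3cc(OCc5ccccc5)cc(OCc5ccccc5)c3C[C@H]2O)cc1 | intermediate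
14 | (2S,3S)-3,5,7-tris(benzyloxy)-2-[4-(benzyloxy)phenyl]-4-ethoxychromane (4-ethoxy-tetra-O-benzyl-ent-epiafzelechin, C4 epimers; not isolated) | O(Cc5ccccc5)c1ccc([C@@H]2Oc3cc(OCc5ccccc5)cc(OCc5ccccc5)c3C(OCC)[C@@H]2OCc5ccccc5)cc1 | intermediate
15 | hepta-O-benzyl ent-epiafzelechin-(4α→8)-epiafzelechin (upper unit 2,3-cis-3,4-trans, ent series, 3-O-benzyl; lower unit 2R,3R with free 3-OH) | c1c(OCc5ccccc5)cc(OCc5ccccc5)c2c1O[C@@H](c1ccc(OCc5ccccc5)cc1)[C@@H](OCc5ccccc5)[C@@H]2c1c(OCc5ccccc5)cc(OCc5ccccc5)c2c1O[C@H](c1ccc(OCc5ccccc5)cc1)[C@H](O)C2 | intermediate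
16 | (2R,3R)-3,5,7-tris(benzyloxy)-2-[4-(benzyloxy)phenyl]-4-ethoxychromane (4-ethoxy-tetra-O-benzylepiafzelechin, C4 epimers; not isolated) | O(Cc5ccccc5)c1ccc([C@H]2Oc3cc(OCc5ccccc5)cc(OCc5ccccc5)c3C(OCC)[C@H]2OCc5ccccc5)cc1 | intermediate
17 | undeca-O-benzyl epiafzelechin-(4β→8)-ent-epiafzelechin-(4α→8)-epiafzelechin (free 3-OH on the lower unit) | O(Cc5ccccc5)c1ccc([C@H]2Oc3cc(OCc5ccccc5)cc(OCc5ccccc5)c3[C@H](c3c(OCc5ccccc5)cc(OCc5ccccc5)c4c3O[C@@H](c3ccc(OCc5ccccc5)cc3)[C@@H](OCc5ccccc5)[C@@H]4c3c(OCc5ccccc5)cc(OCc5ccccc5)c4c3O[C@H](c3ccc(OCc5ccccc5)cc3)[C@H](O)C4)[C@H]2OCc5ccccc5)cc1 | intermediate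
18 | epiafzelechin-(4β→8)-ent-epiafzelechin-(4α→8)-epiafzelechin (CNP0191553.2) | Oc1ccc([C@H]2Oc3cc(O)cc(O)c3[C@H](c3c(O)cc(O)c4c3O[C@@H](c3ccc(O)cc3)[C@@H](O)[C@@H]4c3c(O)cc(O)c4c3O[C@H](c3ccc(O)cc3)[C@H](O)C4)[C@H]2O)cc1 | target

**Summary**

Total step count: 12. Longest linear sequence: 8 steps (1, 2, 3, 4, 9, 10, 11, 12).

Steps most likely to fail:

1. Step 11. The first oxocarbenium ion or the C4 cation may be intercepted at the wrong site: attack through a C6 position of 15, over-alkylation of the product at its free upper C8, or capture before ring C has closed with poor facial control at C4. The fallback uses the known two-stage union. It sets out from 13, which is oxidised at C4 with DDQ in CH2Cl2 in the presence of 2-ethoxyethanol to 5,7,4'-tri-O-benzyl-4β-(2-ethoxyethoxy)epiafzelechin F1. Benzylation of the 3-hydroxyl (NaH, BnBr, DMF) gives 3,5,7,4'-tetra-O-benzyl-4β-(2-ethoxyethoxy)epiafzelechin F2. This is then condensed with an excess of 15 under TMSOTf in CH2Cl2 at –78 °C (attack anti to the 3-benzyloxy group), and the route is rejoined at 17. In this fallback ring C of the upper unit is closed before the interflavan bond is made.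

2. Step 10. The same processes may intervene: competing intermolecular capture, C6 attack on 13, further alkylation of 15. The fallback sets out from 11, which is cyclised reductively (Et3SiH, catalytic TMSOTf, CH2Cl2 at high dilution, –78 to –30 °C; the 4-ethoxyflavan 14 is reduced in the flask) to 3,5,7,4'-tetra-O-benzyl-ent-epiafzelechin F3. Oxidation with DDQ and 2-ethoxyethanol gives 3,5,7,4'-tetra-O-benzyl-4α-(2-ethoxyethoxy)-ent-epiafzelechin F4, and TMSOTf-promoted condensation with an excess of 13 at –78 °C rejoins the route at 15.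

3. Step 3 (and its mirror image, step 6). Leakage through a stepwise radical pathway may erode the cis geometry, facial selectivity may be only moderate with the bulky acetal substituent, and the electron-rich epoxide may open on isolation. The fallback gives up asymmetric catalysis. It sets out from 4, which is epoxidised with dimethyldioxirane in acetone at 0 °C (concerted, stereospecific, neutral) to the cis-epoxide as the racemate of 5 and 9. This is opened with 6 as in step 4 to racemic 7/10, and the enantiomers are separated by preparative HPLC on a chiral stationary phase. The route is rejoined at 7 and at 10; since it consumes both enantiomers, none of the material is wasted, and no compound outside the list is made.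

**Further compounds**

F1 | step 11 | 5,7,4'-tri-O-benzyl-4β-(2-ethoxyethoxy)epiafzelechin (2,3-cis-3,4-trans, free 3-OH) | O(Cc5ccccc5)c1ccc([C@H]2Oc3cc(OCc5ccccc5)cc(OCc5ccccc5)c3[C@H](OCCOCC)[C@H]2O)cc1
F2 | step 11 | 3,5,7,4'-tetra-O-benzyl-4β-(2-ethoxyethoxy)epiafzelechin (2,3-cis-3,4-trans) | O(Cc5ccccc5)c1ccc([C@H]2Oc3cc(OCc5ccccc5)cc(OCc5ccccc5)c3[C@H](OCCOCC)[C@H]2OCc5ccccc5)cc1
F3 | step 10 | 3,5,7,4'-tetra-O-benzyl-ent-epiafzelechin, (2S,3S) | O(Cc5ccccc5)c1ccc([C@@H]2Oc3cc(OCc5ccccc5)cc(OCc5ccccc5)c3C[C@@H]2OCc5ccccc5)cc1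
F4 | step 10 | 3,5,7,4'-tetra-O-benzyl-4α-(2-ethoxyethoxy)-ent-epiafzelechin (2,3-cis-3,4-trans) | O(Cc5ccccc5)c1ccc([C@@H]2Oc3cc(OCc5ccccc5)cc(OCc5ccccc5)c3[C@@H](OCCOCC)[C@@H]2OCc5ccccc5)cc1
F0 | step 3 | none | none
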